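**Retrosynthetic overview**
1. Feature: on ring B (C6-C7-C14-C13-C12-C11) the lactone carbon C8 is a former methyl on C7 held 1,3-diaxial to the C11 oxygen, so the δ-lactone ring (C6-C7-C8-C9-O10-C11) is CO (C9) inserted between a C8–H and the O10–H of a 3,3,5-trimethylcyclohexanol.
2. Key disconnection: C8–C9 and C9–O10 by Pb(OAc)4/CO remote carbonylation of the ring B tertiary alcohol with a gem-dimethyl C7. The side chain C1–C4 is added afterwards at the C5 aldehyde (allylboration for C5, vinyl ketone, chelation-controlled MeMgBr for C3).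
3. Precursor from 4,4-dimethylcyclohex-2-enone: CBS reduction and Ireland–Claisen rearrangement (C14–C15, sets C14), allylic oxidation (C11=O), methylenation and double conjugate borylation (C5–O, C13–O, sets C6), MeCeCl2 (C11), oxidation and syn reduction (C13).
4. Order of ring formation: ring B is carried from the starting enone; the lactone ring is the only ring closed, in step 13.

Key step: step 13

Remark: atom numbers are those of the target chain (C1=C2, C3 … C16; ring B = C6-C7-C14-C13-C12-C11) and "cis" or "trans" refer to the ring B face that carries the C14 side chain. The target is a γ-hydroxy acid, so the last work-up is kept at pH 5–6 to avoid closure of C16 onto the C13 hydroxyl.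

**Route**

Step 1
Reactants: 1 4,4-dimethylcyclohex-2-en-1-one
Product: 2 (R)-4,4-dimethylcyclohex-2-en-1-ol
Conditions: (S)-2-methyl-CBS-oxazaborolidine (10 mol%), BH3·SMe2, THF, −20 °C; MeOH quench
Reagents that add atoms: none
Why: Corey–Bakshi–Shibata reduction delivers hydride 1,2 to the face fixed by the catalyst, the alkene arm with the quaternary carbon acting as the large group, so the C12 carbinol should form as the R enantiomer that later relays its configuration to C14.

Step 2
Reactants: 2 (R)-4,4-dimethylcyclohex-2-en-1-ol; 3 2-methylpropanoyl chloride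
Product: 4 (R)-4,4-dimethylcyclohex-2-en-1-yl 2-methylpropanoate
Conditions: pyridine, DMAP (cat.), CH2Cl2, 0 °C to rt
Reagents that add atoms: 2-methylpropanoyl chloride, CC(C)C(Cl)=O
Why: DMAP-catalysed acylation of a secondary allylic alcohol by an acid chloride is fast and leaves the carbinol stereocentre untouched.

Step 3
Reactants: 4 (R)-4,4-dimethylcyclohex-2-en-1-yl 2-methylpropanoate
Product: 7 2-[(1R)-6,6-dimethylcyclohex-2-en-1-yl]-2-methylpropanoic acid, via silyl ketene acetal 5 (not isolated), via trimethylsilyl ester 6 (not isolated)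
Conditions: LiN(i-Pr)2, Me3SiCl, Et3N, THF, −78 °C, then 65 °C; 1 M HCl
Reagents that add atoms: none
Why: Ireland–Claisen rearrangement of the isobutyrate silyl ketene acetal (no enolate geometry issue) is suprafacial, so the C14–C15 bond forms intramolecularly on the face that carried the C12 oxygen and the C12 configuration is transferred to C14 next to the gem-dimethyl carbon.

Step 4
Reactants: 7 2-[(1R)-6,6-dimethylcyclohex-2-en-1-yl]-2-methylpropanoic acid; 8 2-(trimethylsilyl)ethanol
Product: 9 2-(trimethylsilyl)ethyl 2-[(1R)-6,6-dimethylcyclohex-2-en-1-yl]-2-methylpropanoate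
Conditions: PPh3, DIAD, THF, 0 °C to rt
Reagents that add atoms: 2-(trimethylsilyl)ethanol, C[Si](C)(C)CCO
Why: Mitsunobu esterification uses the hindered carboxylate as nucleophile at the primary carbon of the activated alcohol, so the congested acyl carbon is never attacked and a fluoride-labile ester results.

Step 5
Reactants: 9 2-(trimethylsilyl)ethyl 2-[(1R)-6,6-dimethylcyclohex-2-en-1-yl]-2-methylpropanoate
Product: 10 enone 2-(trimethylsilyl)ethyl 2-[(1R)-6,6-dimethyl-4-oxocyclohex-2-en-1-yl]-2-methylpropanoate (C11 ketone, C12=C13)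
Conditions: Rh2(cap)4 (dirhodium tetrakis(caprolactamate), 1 mol%), t-BuOOH (5 equiv), K2CO3 (0.5 equiv), CH2Cl2, rt
Reagents that add atoms: tert-butyl hydroperoxide, CC(C)(C)OO
Why: Dirhodium-catalysed allylic C–H oxidation with t-BuOOH should abstract from the open C11 methylene (C14–H is buried between two quaternary carbons) and deliver oxygen to the unhindered C11 end of the allyl radical, giving the enone without touching C14.

Step 6
Reactants: 10 enone (C11 ketone, C12=C13); 11 N,N-dimethylmethyleneiminium iodide (Eschenmoser's salt)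
Product: 14 dienone 2-(trimethylsilyl)ethyl 2-[(1R)-6,6-dimethyl-5-methylidene-4-oxocyclohex-2-en-1-yl]-2-methylpropanoate, via Mannich base 12 (not isolated), via trimethylammonium iodide 13 (not isolated)
Conditions: LiN(i-Pr)2, THF, −78 °C; 11, −78 to 0 °C; MeI, CH2Cl2, rt; NaHCO3 (aq)
Reagents that add atoms: N,N-dimethylmethyleneiminium iodide, C=[N+](C)C.[I-]
Why: The kinetic cross-conjugated enolate can form only at C6 (the other α carbon is vinylic), and its Mannich reaction followed by N-methylation and elimination is the standard α-methylenation, creating no stereocentre.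

Step 7
Reactants: 14 dienone (C6=CH2, C12=C13); 15 bis(pinacolato)diboron
Product: 17 keto diol 2-(trimethylsilyl)ethyl 2-[2-hydroxy-5-(hydroxymethyl)-6,6-dimethyl-4-oxocyclohexyl]-2-methylpropanoate (C13-OH trans and C6-CH2OH cis to the C14 side chain), via bis-boronate 16 (not isolated)
Conditions: 15 (2.4 equiv), CuCl (5 mol%), DPEphos (5 mol%), NaOt-Bu (10 mol%), MeOH (4 equiv), THF, rt; then NaBO3·4H2O, THF–H2O, rt
Reagents that add atoms: sodium perborate, [Na+].[O-]B1OO1
Why: Copper-catalysed conjugate borylation adds boron to both β carbons (C5, then C13 anti to the C14 side chain), methanol protonates the C6 enolate on the face away from that side chain so that C5 ends cis to it (also the equatorial epimer favoured on any equilibration), and perborate oxidises both C–B bonds with retention; the C13 configuration is inconsequential because it is reset in steps 10 and 11.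

Step 8
Reactants: 17 keto diol; 18 tert-butyldimethylsilyl chloride
Product: 19 C5 tert-butyldimethylsilyl ether of keto diol 17
Conditions: imidazole, CH2Cl2, 0 °C
Reagents that add atoms: tert-butyldimethylsilyl chloride, CC(C)(C)[Si](C)(C)Cl
Why: Silylation is selective for the primary C5 hydroxyl over the secondary C13 hydroxyl flanked by the C14 side chain.

Step 9
Reactants: 19 C5 silyl ether ketone; 20 methyllithium
Product: 21 diol with C11 tertiary alcohol (C11-OH cis to C5 and to the C14 side chain, C13-OH trans)
Conditions: MeLi, CeCl3 (anhydrous, 3.5 equiv each), THF, −78 °C; aq. NH4Cl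
Reagents that add atoms: methyllithium, [Li]C
Why: Organocerium 1,2-addition (non-basic, so no enolisation or β-elimination) should occur by equatorial attack, opposite to the axial C7 methyl and trans to the adjacent equatorial C6 substituent (1,2-induction), placing the C11 hydroxyl axial and cis to C5.

Step 10
Reactants: 21 diol with C11 tertiary alcohol
Product: 22 β-hydroxy ketone with C13 ketone and free C11 tertiary hydroxyl
Conditions: Dess–Martin periodinane, NaHCO3, CH2Cl2, 0 °C to rt
Reagents that add atoms: none
Why: Buffered Dess–Martin oxidation converts only the secondary C13 alcohol, the tertiary alcohol being inert, and the neutral conditions avoid retro-aldol cleavage and enolisation at the hindered C14.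

Step 11
Reactants: 22 β-hydroxy ketone (C13 ketone)
Product: 23 syn-1,3-diol (C13-OH cis to the C14 side chain and to C11-OH)
Conditions: Et2BOMe, NaBH4, THF–MeOH (4:1), −78 °C; AcOH, MeOH evaporation
Reagents that add atoms: none
Why: Narasaka–Prasad 1,3-syn reduction: the boron chelate of the axial C11 oxygen and the C13 carbonyl lets hydride enter only from the equatorial side, which is also the side away from the axial C7 methyl, giving the axial C13 alcohol cis to C14–C15.

Step 12
Reactants: 23 syn-1,3-diol; 24 acetic anhydride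
Product: 25 precursor 2-(trimethylsilyl)ethyl ester with C13 acetate, C5 silyl ether and free C11 tertiary alcohol (ring B, gem-dimethyl C7)
Conditions: Ac2O, pyridine, DMAP (cat.), CH2Cl2, rt to 40 °C
Reagents that add atoms: acetic anhydride, CC(=O)OC(C)=O
Why: DMAP-catalysed acetylation takes the secondary C13 alcohol and leaves the tertiary C11 alcohol free for the key step.

Step 13
Reactants: 25 ring B tertiary alcohol (precursor); 26 carbon monoxide
Product: 27 protected 2-oxabicyclo[3.3.1]nonan-3-one (δ-lactone C9(=O)–O10–C11, C5 silyl ether, C13 acetate, C16 2-(trimethylsilyl)ethyl ester)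
Conditions: Pb(OAc)4 (2 equiv), CO (80 atm), benzene, 40 °C
Reagents that add atoms: carbon monoxide, [C-]#[O+]
Why: Ligand exchange gives the lead alkoxide of C11–OH, whose homolysis furnishes the alkoxy radical; this abstracts hydrogen from the syn-axial C7 methyl through a six-membered chair-like transition state (1,5-hydrogen transfer), the primary C8 radical adds CO under pressure (C8–C9), and the acyl radical is oxidised by lead and captured by the C11 oxygen (C9–O10). The closest known reaction type is the lead tetraacetate remote carbonylation of saturated alcohols to δ-lactones. The lactone ring closes by a six-membered O-acylation at the acyl carbon (6-exo), giving the 2-oxabicyclo[3.3.1]nonan-3-one. C7 becomes stereogenic and its configuration is relayed from C11, because only the methyl cis to the oxygen is within reach. The step needs hydrogen transfer to win over β-scission and CO capture to win over oxidative ether closure: in the only chair that keeps the C6 and C14 substituents equatorial the C11 oxygen and one C7 methyl are 1,3-diaxial, β-scission could release only unstabilised alkyl radicals because C13 is an acetate and not a ketone, and the high CO pressure intercepts the C8 radical.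

Step 14
Reactants: 27 protected bicyclic lactone
Product: 28 C5 primary alcohol of the bicyclic lactone
Conditions: HF·pyridine, pyridine, THF, 0 °C to rt
Reagents that add atoms: none
Why: Buffered HF·pyridine desilylation removes the primary silyl ether and should spare the acetate, the lactone and the 2-(trimethylsilyl)ethyl ester, which needs free fluoride ion.

Step 15
Reactants: 28 C5 primary alcohol
Product: 29 C5 aldehyde of the bicyclic lactone
Conditions: Dess–Martin periodinane, NaHCO3, CH2Cl2, 0 °C
Reagents that add atoms: none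
Why: Dess–Martin oxidation under buffered, non-basic conditions gives the aldehyde without epimerising C6 or opening the lactone.

Step 16
Reactants: 29 C5 aldehyde; 30 (−)-B-allyldiisopinocampheylborane (from (+)-α-pinene)
Product: 31 (5S)-homoallylic alcohol (C5-OH, C4H2, C3H=C2H2)
Conditions: 30 (1.5 equiv), Et2O, −78 °C; then NaBO3·4H2O, THF–H2O
Reagents that add atoms: (−)-B-allyldiisopinocampheylborane, C=CCB([C@@H]1C[C@@H]2C[C@H]([C@H]1C)C2(C)C)[C@@H]1C[C@@H]2C[C@H]([C@H]1C)C2(C)C
Why: Brown allylboration through a closed chair transition state is reagent-controlled even with hindered α-branched aldehydes, and this enantiomer of the reagent should deliver the allyl group to the face giving the 5S carbinol.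

Step 17
Reactants: 31 (5S)-homoallylic alcohol
Product: 32 β-hydroxy aldehyde (C3 aldehyde, C5-OH)
Conditions: O3, CH2Cl2, −78 °C; PPh3
Reagents that add atoms: ozone, [O-][O+]=O
Why: Ozonolysis with reductive work-up cleaves the only alkene and leaves C3 as the aldehyde.

Step 18
Reactants: 32 β-hydroxy aldehyde; 33 vinylmagnesium bromide
Product: 34 allylic alcohol diol (C3 epimers, C5-OH)
Conditions: CH2=CHMgBr (3.5 equiv), THF, −78 °C; aq. NH4Cl
Reagents that add atoms: vinylmagnesium bromide, C=C[Mg]Br
Why: Grignard addition to the aldehyde at −78 °C is much faster than attack on the hindered lactone, acetate or ester, and the C3 configuration is irrelevant because it is oxidised next.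

Step 19
Reactants: 34 allylic alcohol diol
Product: 35 β-hydroxy vinyl ketone (C3 ketone, C5-OH)
Conditions: MnO2 (activated, excess), CH2Cl2, rt
Reagents that add atoms: none
Why: MnO2 oxidises the allylic alcohol selectively and leaves the hindered saturated C5 alcohol, which is needed free for the next step.

Step 20
Reactants: 35 β-hydroxy vinyl ketone; 36 methylmagnesium bromide
Product: 37 protected target (3R,5S)-diol with C13 acetate and C16 2-(trimethylsilyl)ethyl ester
Conditions: MeMgBr (3 equiv), CH2Cl2–Et2O, −78 °C; aq. NH4Cl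
Reagents that add atoms: methylmagnesium bromide, C[Mg]Br
Why: Chelation-controlled 1,2-addition: the C5 magnesium alkoxide and the C3 carbonyl form a six-membered chelate with C6 and the vinyl group equatorial, and axial attack of methyl should give the 1,3-syn diol, i.e. 3R.

Step 21
Reactants: 37 protected target
Product: 39 target CNP0297019.1, via tetrabutylammonium carboxylate 38 (not isolated)
Conditions: Bu4NF, THF, rt; then K2CO3, MeOH, rt; pH 5.5 phosphate buffer, 0 °C
Reagents that add atoms: none
Why: Fluoride-induced β-elimination cleaves the 2-(trimethylsilyl)ethyl ester first, so the C16 carboxylate cannot lactonise when mild methanolysis then removes the C13 acetate; the tertiary-alkyl δ-lactone is the least reactive ester present.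

**Compound list**
1 | 4,4-dimethylcyclohex-2-en-1-one | CC1(C)CCC(=O)C=C1 | starting material
2 | (R)-4,4-dimethylcyclohex-2-en-1-ol | O[C@H]1C=CC(C)(C)CC1 | intermediate
3 | 2-methylpropanoyl chloride | CC(C)C(Cl)=O | starting material
4 | (R)-4,4-dimethylcyclohex-2-en-1-yl 2-methylpropanoate | CC(C)C(=O)O[C@H]1C=CC(C)(C)CC1 | intermediate
5 | trimethylsilyl ketene acetal of 4 | CC(C)=C(O[Si](C)(C)C)O[C@H]1C=CC(C)(C)CC1 | intermediate
6 | trimethylsilyl 2-[(1R)-6,6-dimethylcyclohex-2-en-1-yl]-2-methylpropanoate | C[Si](C)(C)OC(=O)C(C)(C)[C@@H]1C=CCCC1(C)C | intermediate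
7 | 2-[(1R)-6,6-dimethylcyclohex-2-en-1-yl]-2-methylpropanoic acid | OC(=O)C(C)(C)[C@@H]1C=CCCC1(C)C | intermediate
8 | 2-(trimethylsilyl)ethanol | C[Si](C)(C)CCO | starting material
9 | 2-(trimethylsilyl)ethyl 2-[(1R)-6,6-dimethylcyclohex-2-en-1-yl]-2-methylpropanoate | C[Si](C)(C)CCOC(=O)C(C)(C)[C@@H]1C=CCCC1(C)C | intermediate
10 | 2-(trimethylsilyl)ethyl 2-[(1R)-6,6-dimethyl-4-oxocyclohex-2-en-1-yl]-2-methylpropanoate | C[Si](C)(C)CCOC(=O)C(C)(C)[C@@H]1C=CC(=O)CC1(C)C | intermediate
11 | N,N-dimethylmethyleneiminium iodide (Eschenmoser's salt) | C=[N+](C)C.[I-] | starting material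
12 | Mannich base, 5-(dimethylaminomethyl) derivative of 10 (C6 epimers) | C[Si](C)(C)CCOC(=O)C(C)(C)[C@@H]1C=CC(=O)C(CN(C)C)C1(C)C | intermediate
13 | trimethylammonium iodide of 12 | C[Si](C)(C)CCOC(=O)C(C)(C)[C@@H]1C=CC(=O)C(C[N+](C)(C)C)C1(C)C.[I-] | intermediate
14 | 2-(trimethylsilyl)ethyl 2-[(1R)-6,6-dimethyl-5-methylidene-4-oxocyclohex-2-en-1-yl]-2-methylpropanoate | C[Si](C)(C)CCOC(=O)C(C)(C)[C@@H]1C=CC(=O)C(=C)C1(C)C | intermediate
15 | bis(pinacolato)diboron | CC1(C)OB(OC1(C)C)B1OC(C)(C)C(C)(C)O1 | starting material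
16 | C5,C13-bis(pinacolboronate) ketone (C13-B trans, C5 cis to the C14 side chain) | C[Si](C)(C)CCOC(=O)C(C)(C)[C@@H]1[C@@H](B2OC(C)(C)C(C)(C)O2)CC(=O)[C@H](CB2OC(C)(C)C(C)(C)O2)C1(C)C | intermediate
17 | keto diol (C11 ketone, C13-OH trans, C6-CH2OH cis to the C14 side chain) | C[Si](C)(C)CCOC(=O)C(C)(C)[C@@H]1[C@@H](O)CC(=O)[C@H](CO)C1(C)C | intermediate
18 | tert-butyldimethylsilyl chloride | CC(C)(C)[Si](C)(C)Cl | starting material
19 | C5 tert-butyldimethylsilyl ether of 17 | C[Si](C)(C)CCOC(=O)C(C)(C)[C@@H]1[C@@H](O)CC(=O)[C@H](CO[Si](C)(C)C(C)(C)C)C1(C)C | intermediate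
20 | methyllithium | [Li]C | starting material
21 | diol with C11 tertiary alcohol (C11-OH cis to C5, C13-OH trans to the C14 side chain) | C[Si](C)(C)CCOC(=O)C(C)(C)[C@@H]1[C@@H](O)C[C@](C)(O)[C@H](CO[Si](C)(C)C(C)(C)C)C1(C)C | intermediate
22 | β-hydroxy ketone (C13 ketone, C11 tertiary alcohol) | C[Si](C)(C)CCOC(=O)C(C)(C)[C@@H]1C(=O)C[C@](C)(O)[C@H](CO[Si](C)(C)C(C)(C)C)C1(C)C | intermediate
23 | syn-1,3-diol (C13-OH cis to the C14 side chain and to C11-OH) | C[Si](C)(C)CCOC(=O)C(C)(C)[C@@H]1[C@H](O)C[C@](C)(O)[C@H](CO[Si](C)(C)C(C)(C)C)C1(C)C | intermediate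
24 | acetic anhydride | CC(=O)OC(C)=O | starting material
25 | key-step precursor, ring B tertiary alcohol with gem-dimethyl C7 (C13 acetate, C5 silyl ether, C16 2-(trimethylsilyl)ethyl ester) | CC(C)(C)[Si](C)(C)OC[C@@H]1C(C)(C)[C@H](C(C)(C)C(=O)OCC[Si](C)(C)C)[C@H](OC(C)=O)C[C@]1(C)O | intermediate
26 | carbon monoxide | [C-]#[O+] | starting material
27 | key-step product, protected 2-oxabicyclo[3.3.1]nonan-3-one | CC(C)(C)[Si](C)(C)OC[C@@H]1[C@]2(C)CC(=O)O[C@@]1(C)C[C@@H](OC(C)=O)[C@H]2C(C)(C)C(=O)OCC[Si](C)(C)C | intermediate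
28 | C5 primary alcohol of the bicyclic lactone | OC[C@@H]1[C@]2(C)CC(=O)O[C@@]1(C)C[C@@H](OC(C)=O)[C@H]2C(C)(C)C(=O)OCC[Si](C)(C)C | intermediate
29 | C5 aldehyde of the bicyclic lactone | O=C[C@@H]1[C@]2(C)CC(=O)O[C@@]1(C)C[C@@H](OC(C)=O)[C@H]2C(C)(C)C(=O)OCC[Si](C)(C)C | intermediate
30 | (−)-B-allyldiisopinocampheylborane | C=CCB([C@@H]1C[C@@H]2C[C@H]([C@H]1C)C2(C)C)[C@@H]1C[C@@H]2C[C@H]([C@H]1C)C2(C)C | starting material
31 | (5S)-homoallylic alcohol | C=CC[C@H](O)[C@@H]1[C@]2(C)CC(=O)O[C@@]1(C)C[C@@H](OC(C)=O)[C@H]2C(C)(C)C(=O)OCC[Si](C)(C)C | intermediate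
32 | β-hydroxy aldehyde (C3 aldehyde, 5S) | O=CC[C@H](O)[C@@H]1[C@]2(C)CC(=O)O[C@@]1(C)C[C@@H](OC(C)=O)[C@H]2C(C)(C)C(=O)OCC[Si](C)(C)C | intermediate
33 | vinylmagnesium bromide | C=C[Mg]Br | starting material
34 | allylic alcohol diol (C3 epimers, 5S) | C=CC(O)C[C@H](O)[C@@H]1[C@]2(C)CC(=O)O[C@@]1(C)C[C@@H](OC(C)=O)[C@H]2C(C)(C)C(=O)OCC[Si](C)(C)C | intermediate
35 | β-hydroxy vinyl ketone (5S) | C=CC(=O)C[C@H](O)[C@@H]1[C@]2(C)CC(=O)O[C@@]1(C)C[C@@H](OC(C)=O)[C@H]2C(C)(C)C(=O)OCC[Si](C)(C)C | intermediate
36 | methylmagnesium bromide | C[Mg]Br | starting material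
37 | protected target (3R,5S), C13 acetate, C16 2-(trimethylsilyl)ethyl ester | C=C[C@](C)(O)C[C@H](O)[C@@H]1[C@]2(C)CC(=O)O[C@@]1(C)C[C@@H](OC(C)=O)[C@H]2C(C)(C)C(=O)OCC[Si](C)(C)C | intermediate
38 | tetrabutylammonium C16 carboxylate with C13 acetate | C=C[C@](C)(O)C[C@H](O)[C@@H]1[C@]2(C)CC(=O)O[C@@]1(C)C[C@@H](OC(C)=O)[C@H]2C(C)(C)C(=O)[O-].CCCC[N+](CCCC)(CCCC)CCCC | intermediate
39 | CNP0297019.1 | C=C[C@](C)(O)C[C@H](O)[C@@H]1[C@]2(C)CC(=O)O[C@@]1(C)C[C@@H](O)[C@H]2C(C)(C)C(=O)O | target

**Totals and risks**

Total step count: 21. Longest linear sequence: 21 steps (1 to 39); all other reactants are purchased.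

Steps most likely to fail:

1. Step 13. β-Scission of the tertiary alkoxy radical, or oxidation of the C8 radical by tetravalent lead to the cyclic C8–O ether, may outrun CO capture. Fallback: radical generation and carbonylation are separated. From 25, the hypoiodite reaction (PhI(OAc)2, I2, hν, cyclohexane, rt) runs the same 1,5-hydrogen transfer but traps the C8 radical with iodine, giving the δ-iodo alcohol F1. Light-induced atom-transfer carbonylation of the iodide (Pd(PPh3)4 cat., CO 40 atm, K2CO3, benzene, hν) then gives the acyl species that the C11 hydroxyl closes, returning to the route at 27.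

2. Step 7. Protonation of the C6 enolate may show poor facial selectivity, C6 may epimerise during the perborate oxidation, or borylation at the hindered C13 may stay incomplete. Fallback: C6 is set after C11 by hydroboration instead of by protonation. From 10, single conjugate borylation (15, 1.1 equiv, CuCl/DPEphos/NaOt-Bu, MeOH) gives the C13 boronate F2 and NaBO3 gives the β-hydroxy ketone F3. Its dianion (LiN(i-Pr)2, 2.2 equiv; the C13 alkoxide steers enolisation to C6) reacts with 11 to give the Mannich base F4, which loses dimethylamine on warming in toluene with silica to give the α-methylene ketone F5. MeLi/CeCl3 gives the allylic tertiary alcohol F6. BH3·THF, then NaBO3, gives the triol F7, with hydrogen delivered to C6 on the face opposite to the axial C7 methyl and the axial C11 oxygen. Selective silylation with 18 returns to the route at 21.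

3. Step 5. Hydrogen abstraction at C14–H, or oxygen delivery at C13 with allylic transposition, would give isomeric enones. Fallback: a π-allyl palladium pathway instead of a radical one. From 9, allylic acetoxylation (Pd(OAc)2 cat., benzoquinone, AcOH, 50 °C) places acetate at the less hindered C11 terminus of the π-allyl complex to give the allylic acetate F8. Methanolysis (K2CO3, MeOH) gives the allylic alcohol F9, and MnO2 oxidation returns to the route at 10.

Further compounds
F1 | step 13 | δ-iodo alcohol, C8 iodide of 25 | CC(C)(C)[Si](C)(C)OC[C@@H]1[C@](C)(CI)[C@H](C(C)(C)C(=O)OCC[Si](C)(C)C)[C@H](OC(C)=O)C[C@]1(C)O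
F2 | step 7 | C13 pinacolboronate ketone (boron trans to the C14 side chain) | C[Si](C)(C)CCOC(=O)C(C)(C)[C@@H]1[C@@H](B2OC(C)(C)C(C)(C)O2)CC(=O)CC1(C)C
F3 | step 7 | β-hydroxy ketone (C11 ketone, C13-OH trans to the C14 side chain) | C[Si](C)(C)CCOC(=O)C(C)(C)[C@@H]1[C@@H](O)CC(=O)CC1(C)C
F4 | step 7 | C6 Mannich base of F3 (C6 epimers) | C[Si](C)(C)CCOC(=O)C(C)(C)[C@@H]1[C@@H](O)CC(=O)C(CN(C)C)C1(C)C
F5 | step 7 | α-methylene ketone (C6=CH2, C13-OH) | C[Si](C)(C)CCOC(=O)C(C)(C)[C@@H]1[C@@H](O)CC(=O)C(=C)C1(C)C
F6 | step 7 | allylic tertiary alcohol (C11-OH cis to the C14 side chain, C6=CH2) | C[Si](C)(C)CCOC(=O)C(C)(C)[C@@H]1[C@@H](O)C[C@](C)(O)C(=C)C1(C)C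
F7 | step 7 | triol (C5-OH, C11-OH, C13-OH), desilyl 21 | C[Si](C)(C)CCOC(=O)C(C)(C)[C@@H]1[C@@H](O)C[C@](C)(O)[C@H](CO)C1(C)C
F8 | step 5 | C11 allylic acetate of 9 (C11 epimers) | C[Si](C)(C)CCOC(=O)C(C)(C)[C@@H]1C=CC(OC(C)=O)CC1(C)C
F9 | step 5 | C11 allylic alcohol of 9 (C11 epimers) | C[Si](C)(C)CCOC(=O)C(C)(C)[C@@H]1C=CC(O)CC1(C)C
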